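1. Locants: ring A = C1–C2–C3–C4(Me); aromatic ring B = C5–C10 with OH on C7; quinone ring C = C8, C9, C11(=O), C12(OMe), C13(i-Pr), C14(=O); lactone = C4–C(=O)–O–C1.
2. Cuts: O–C1 and C(=O)–C4 together (CO2 is taken out of the o-quinodimethane C1=C10–C5=C4, stored as a C1 pivalate); then C1–O; then ring B at C7–C8 and C9–C10 into a bromoquinone (ring C) and a cyclohexenyl ketene acetal (ring A).
3. Forward: ring C and ring A are made apart, ring B is closed between them by Diels–Alder reaction and aromatisation, C1 is oxygenated through the quinone photoenol, and CO2 is taken up last to close the lactone bridge.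
4. Enabling feature: C1 and C4 sit on the adjacent ring-B atoms C10 and C5, and C5 is para to C8, which carries the C14 carbonyl. C4–H is thus a vinylogous α-proton of C14=O, and once C1=C10 exists C1 is the δ-acceptor of the same carbonyl, so the quinone makes C1=C10–C5=C4 a push–pull diene.
5. Stereochemistry: C1 and C4 are both planar just before the key step; C4 is set there in a chiral ammonium ion pair, and C1 follows because the O–C(=O) bridge can only span one face; all earlier compounds are achiral or racemic.

Key step: step 10

Assumption: the sense of induction of the ammonium catalyst cannot be foreseen; of the two pseudoenantiomeric salts, the one that gives the drawn configuration is used in step 10.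

Step 1
Reactants: 1 1,2,4-trimethoxybenzene
Product: 2 2-(2,3,6-trimethoxyphenyl)propan-2-ol
Conditions: n-BuLi, TMEDA, THF, 0 °C; acetone, −78 °C → rt
Reagents that add atoms: acetone, CC(C)=O
Why: Directed ortho-metalation puts lithium on the ring carbon between the C2 and C4 methoxy groups of 1, and the aryllithium adds to acetone (carbonyl addition).

Step 2
Reactants: 2 2-(2,3,6-trimethoxyphenyl)propan-2-ol
Product: 3 1,2,4-trimethoxy-3-(propan-2-yl)benzene
Conditions: Et3SiH, CF3CO2H, CH2Cl2, 0 °C → rt
Reagents that add atoms: none
Why: Ionic hydrogenation: acid ionises the tertiary benzylic alcohol to a cation that the two ortho methoxy groups stabilise, and the silane delivers hydride.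

Step 3
Reactants: 3 1,2,4-trimethoxy-3-(propan-2-yl)benzene
Product: 4 1-bromo-2,4,5-trimethoxy-3-(propan-2-yl)benzene
Conditions: NBS, MeCN, 0 °C → rt
Reagents that add atoms: N-bromosuccinimide, O=C1CCC(=O)N1Br
Why: Electrophilic aromatic bromination should go to the one free position that is ortho to a methoxy group and para to another, the carbon next to the methoxy group that flanks the isopropyl group.

Step 4
Reactants: 4 1-bromo-2,4,5-trimethoxy-3-(propan-2-yl)benzene
Product: 5 2-bromo-5-methoxy-6-(propan-2-yl)cyclohexa-2,5-diene-1,4-dione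
Conditions: (NH4)2Ce(NO3)6, MeCN–H2O, 0 °C
Reagents that add atoms: water, O
Why: Oxidative demethylation of the para-dimethoxy pair by tetravalent cerium gives the 1,4-benzoquinone and leaves the third methoxy group and the bromine in place (CAN oxidation of a hydroquinone dimethyl ether).

Step 5
Reactants: 6 2-methylcyclohexanone (racemic)
Product: 7 ethyl 2-(2-methylcyclohexylidene)acetate
Conditions: (EtO)2P(O)CH2CO2Et, NaH, THF, 0 °C → reflux
Reagents that add atoms: triethyl phosphonoacetate, CCOC(=O)CP(=O)(OCC)OCC
Why: Horner–Wadsworth–Emmons olefination of the ketone should give the α,β-unsaturated ester mainly as the E isomer, in which the ester is syn to the ring CH2.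

Step 6
Reactants: 7 ethyl 2-(2-methylcyclohexylidene)acetate
Product: 8 [1-ethoxy-2-(6-methylcyclohex-1-en-1-yl)ethenyl]oxy(trimethyl)silane
Conditions: LiN(i-Pr)2, THF, −78 °C; Me3SiCl, −78 °C → rt; used crude
Reagents that add atoms: chlorotrimethylsilane, C[Si](C)(C)Cl
Why: Kinetic γ-deprotonation of the enoate takes a ring CH2 proton syn to the ester and O-silylation of the dienolate gives the vinylketene acetal with the C4 methine untouched (deconjugative dienolate formation).

Step 7
Reactants: 5 2-bromo-5-methoxy-6-(propan-2-yl)cyclohexa-2,5-diene-1,4-dione; 8 [1-ethoxy-2-(6-methylcyclohex-1-en-1-yl)ethenyl]oxy(trimethyl)silane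
Product: 10 quinone phenol (C7–OH; C12–OMe; C13–i-Pr; C11/C14 quinone; ring A C1H2–C2H2–C3H2–C4H(Me); racemic), via bromo ketal cycloadduct 9 (not isolated)
Conditions: CH2Cl2, −20 °C → rt; then SiO2, rt
Reagents that add atoms: none
Why: Diels–Alder reaction of a vinylketene acetal with a 2-bromoquinone, in which the halogen steers the nucleophilic diene terminus C10 to the unhalogenated quinone carbon C9 and the acetal carbon C7 to C8, followed by loss of HBr, ethanol and the silyl group to aromatise ring B.

Step 8
Reactants: 10 quinone phenol
Product: 11 7-O-triisopropylsilyl ether of 10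
Conditions: i-Pr3SiCl, imidazole, DMF, 40 °C
Reagents that add atoms: chlorotri(propan-2-yl)silane, CC(C)[Si](Cl)(C(C)C)C(C)C
Why: Silylation of the hydrogen-bonded phenol (silyl ether formation); the ether switches off excited-state proton transfer for step 9 and phenoxide formation for step 10 and offers no hydrogen to the excited C14 carbonyl.

Step 9
Reactants: 11 7-O-triisopropylsilyl ether of 10
Product: 14 C1 pivalate of 11 (racemic; both C1/C4 diastereomers), via photoenol 12 (not isolated), via hydroquinone pivalate 13 (not isolated)
Conditions: hν (405 nm), t-BuCO2H (excess), MeCN, O2 (1 atm), rt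
Reagents that add atoms: pivalic acid, CC(C)(C)C(O)=O
Why: Photoenolisation of a peri-alkyl naphthoquinone: the excited C11 carbonyl abstracts a C1 hydrogen across the bay, the quinone methide photoenol 12 adds the carboxylic acid at C1 as it is known to add water, and O2 returns hydroquinone 13 to the quinone, C4–H being out of reach of either carbonyl.

Step 10
Reactants: 14 C1 pivalate of 11
Product: 17 (1R,4S)-lactone 7-O-triisopropylsilyl ether, via o-quinodimethane 15 (not isolated), via carbonate enolate 16 (not isolated)
Conditions: CO2 (1 atm), Cs2CO3, MeOH (20 mol %), O-allyl-N-(9-anthracenylmethyl)cinchonidinium or -cinchoninium bromide (10 mol %; the pseudoenantiomer is selected for the (1R,4S)-lactone), toluene–CH2Cl2, 0 °C → rt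
Reagents that add atoms: carbon dioxide, O=C=O
Why: Proposed new method: Carbonate removes C4–H of 14, a vinylogous α-proton of the C14 carbonyl relayed through ring B, and the extended enolate expels pivalate from C1 to give the o-quinodimethane 15 (C1=C10–C5=C4), a push–pull diene that is electrophilic only at C1 (δ-carbon of the C14 dienone; C4 is deactivated by the C7 silyloxy donor). Methyl carbonate, formed from the catalytic methoxide and CO2, adds through oxygen to C1, which restores aromatic ring B and makes C4 the terminus of the vinylogous enolate 16, and C4 then attacks the tethered carbonate carbonyl (6-exo-trig, Dieckmann-type) with release of methoxide for the next turnover; the net result is a stepwise formal [4+2] addition of CO2 across C1 and C4 that closes the δ-lactone as the third bridge of a 2-oxabicyclo[2.2.2]octanone. The closest known reaction types are the [4+2] capture of CO2 by hydroxy-o-quinodimethanes (photoenols of o-alkylaryl ketones), the conjugate addition of oxygen nucleophiles to quinone methides and the intramolecular acylation of enolates by carbonates; their combination on a quinone-derived o-quinodimethane is new. The C4 configuration is set in the C–C bond-forming step inside the ion pair of enolate 16 and the chiral ammonium cation, the two C1 epimers of 16 being in equilibrium through 15, and C1 is then fixed as cis by the bridge. The step needs the CO2 orientation O to C1 and C to C4 and a ring closure that outruns aromatisation of ring A; the first is secured by the C14 carbonyl and the C7 ether as described, the second by the weak CO2-buffered base, and the silyl group keeps O7 from forming a phenoxide that would quench the C4–H acidity.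

Step 11
Reactants: 17 (1R,4S)-lactone 7-O-triisopropylsilyl ether
Product: 18 target CNP0271770.1
Conditions: HF·pyridine, THF, 0 °C → rt
Reagents that add atoms: none
Why: Fluoride cleavage of the aryl silyl ether under acidic conditions (desilylation) frees the C7 phenol without opening the lactone or touching the vinylogous ester.

Compound list (tricyclic compounds carry the plan locants)

1 | 1,2,4-trimethoxybenzene | COc1ccc(OC)c(OC)c1 | starting material
2 | 2-(2,3,6-trimethoxyphenyl)propan-2-ol | COc1ccc(OC)c(C(C)(C)O)c1OC | intermediate
3 | 1,2,4-trimethoxy-3-(propan-2-yl)benzene | COc1ccc(OC)c(C(C)C)c1OC | intermediate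
4 | 1-bromo-2,4,5-trimethoxy-3-(propan-2-yl)benzene | COc1cc(Br)c(OC)c(C(C)C)c1OC | intermediate
5 | 2-bromo-5-methoxy-6-(propan-2-yl)cyclohexa-2,5-diene-1,4-dione | COC1=C(C(C)C)C(=O)C(Br)=CC1=O | intermediate
6 | 2-methylcyclohexanone (racemic) | CC1CCCCC1=O | starting material
7 | ethyl 2-(2-methylcyclohexylidene)acetate (racemic, mainly E) | CCOC(=O)C=C1CCCCC1C | intermediate
8 | [1-ethoxy-2-(6-methylcyclohex-1-en-1-yl)ethenyl]oxy(trimethyl)silane (racemic) | CCOC(O[Si](C)(C)C)=CC1=CCCCC1C | intermediate
9 | bromo ketal cycloadduct (C8–Br, C7(OEt)(OSiMe3), C5=C6; diastereomer mixture) | COC1=C(C(C)C)C(=O)C2(Br)C(C1=O)C3CCCC(C)C3=CC2(OCC)O[Si](C)(C)C | intermediate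
10 | 7-hydroxy-12-methoxy-4-methyl-13-(propan-2-yl)-1,2,3,4-tetrahydrophenanthrene-11,14-dione (racemic) | COC1=C(C(C)C)C(=O)c2c(O)cc3c(c2C1=O)CCCC3C | intermediate
11 | 7-O-triisopropylsilyl ether of 10 (racemic) | COC1=C(C(C)C)C(=O)c2c(O[Si](C(C)C)(C(C)C)C(C)C)cc3c(c2C1=O)CCCC3C | intermediate
12 | quinone methide photoenol of 11 (C1=C10, C9=C11–OH, C14=O) | COC1=C(C(C)C)C(=O)C2=C(O[Si](C(C)C)(C(C)C)C(C)C)C=C3C(C)CCC=C3C2=C1O | intermediate
13 | 11,14-hydroquinone with C1 pivalate | COc1c(C(C)C)c(O)c2c(O[Si](C(C)C)(C(C)C)C(C)C)cc3c(c2c1O)C(OC(=O)C(C)(C)C)CCC3C | intermediate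
14 | 1-pivaloyloxy derivative of 11 (racemic, both C1/C4 diastereomers) | COC1=C(C(C)C)C(=O)c2c(O[Si](C(C)C)(C(C)C)C(C)C)cc3c(c2C1=O)C(OC(=O)C(C)(C)C)CCC3C | intermediate
15 | o-quinodimethane (C1=C10, C4=C5, C6=C7–OSi, C8=C9, quinone ring C) | COC1=C(C(C)C)C(=O)C2=C(C1=O)C3=CCCC(C)=C3C=C2O[Si](C(C)C)(C(C)C)C(C)C | intermediate
16 | C1 methyl carbonate, C14 enolate (anion, paired with the chiral ammonium; both C1 epimers) | COC1=C(C(C)C)C([O-])=C2C(O[Si](C(C)C)(C(C)C)C(C)C)=CC3=C(C)CCC(OC(=O)OC)C3=C2C1=O | intermediate
17 | (1R,4S)-lactone (C4–C(=O)–O–C1) 7-O-triisopropylsilyl ether | COC1=C(C(C)C)C(=O)c2c(O[Si](C(C)C)(C(C)C)C(C)C)cc3c(c2C1=O)[C@H]1CC[C@]3(C)C(=O)O1 | intermediate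
18 | CNP0271770.1: (5R,8S)-10-hydroxy-3-methoxy-8-methyl-2-(propan-2-yl)-5,6,7,8-tetrahydro-5,8-(epoxymethano)phenanthrene-1,4,12-trione, (1R,4S) in plan locants | COC1=C(C(C)C)C(=O)c2c(O)cc3c(c2C1=O)[C@H]1CC[C@]3(C)C(=O)O1 | target

Total step count: 11. Longest linear sequence: 9 steps (steps 1–4, then 7–11).

Steps most likely to fail

Step 10. Several processes may go wrong. The vinylogous deprotonation at C4 may be too slow under the CO2-buffered base. The o-quinodimethane may be lost to ring-A aromatisation or a 1,5-hydrogen shift before it is captured. Facial control in the ion-paired acylation may be poor.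

The fallback sets out from 5 and comes back at 17; it makes the C4 quaternary centre first by known chemistry and closes only the O–C1 bond at the end. Commercial tert-butyl 2-oxocyclohexane-1-carboxylate would be methylated under asymmetric phase-transfer conditions (MeI, CsOH·H2O, a chiral N-spiro binaphthyl quaternary ammonium bromide, toluene) to tert-butyl (S)-1-methyl-2-oxocyclohexane-1-carboxylate F1. Peterson olefination (Me3SiCH2CO2Et, LiN(i-Pr)2, THF) would give tert-butyl (S)-2-(2-ethoxy-2-oxoethylidene)-1-methylcyclohexane-1-carboxylate F2. Its only γ-CH2 would be deprotonated and the dienolate silylated (LiN(i-Pr)2, Me3SiCl) to the silyl ketene acetal F3. Diels–Alder reaction with 5 and aromatisation as in step 7 should give the (4S)-quinone phenol tert-butyl ester F4, which would be silylated as in step 8 to its 7-O-triisopropylsilyl ether F5. Irradiation (405 nm, MeCN, O2) should form the C1=C10 photoenol, which the ester carbonyl oxygen captures at C1 with loss of 2-methylpropene. Reoxidation then gives 17, whose C1 configuration is fixed by the bridge from the (S) centre of F1.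

Step 9. The photoenol may return to the quinone faster than the weakly nucleophilic acid adds, and the hydroquinone adduct may revert before it is reoxidised.

The fallback sets out from 11 and comes back at 14; it is thermal. C1–H is the most acidic C–H of 11 (vinylogous α-proton of C11=O), so DBU under O2 in the presence of P(OEt)3 (MeCN, 0 °C) should oxygenate the extended enolate at C1. The hydroperoxide is reduced in the flask to the C1 alcohol F6. Acylation (t-BuCOCl, DMAP, pyridine) then gives 14.

Step 6. Regiocontrol of the deprotonation may be lost: the minor Z enoate is deprotonated at the C4 methine and leads to the tetrasubstituted diene isomer, and proton transfer may scramble the dienolates.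

The fallback sets out from 6 and comes back at 8; it fixes the double-bond position before the ester is introduced. The kinetic enolate of 6 (LiN(i-Pr)2, THF, −78 °C) would be trapped with PhNTf2 as 6-methylcyclohex-1-en-1-yl trifluoromethanesulfonate F7. Negishi coupling with the Reformatsky reagent BrZnCH2CO2Et (Pd(PPh3)4, THF) would give ethyl 2-(6-methylcyclohex-1-en-1-yl)acetate F8. Plain α-deprotonation and silylation (LiN(i-Pr)2, Me3SiCl) then give 8.

Further compounds
F1 | step 10 | tert-butyl (S)-1-methyl-2-oxocyclohexane-1-carboxylate | O=C1CCCC[C@]1(C)C(=O)OC(C)(C)C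
F2 | step 10 | tert-butyl (S)-2-(2-ethoxy-2-oxoethylidene)-1-methylcyclohexane-1-carboxylate | CCOC(=O)C=C1CCCC[C@]1(C)C(=O)OC(C)(C)C
F3 | step 10 | tert-butyl (S)-2-[2-ethoxy-2-(trimethylsilyloxy)ethenyl]-1-methylcyclohex-2-ene-1-carboxylate | CCOC(O[Si](C)(C)C)=CC1=CCCC[C@]1(C)C(=O)OC(C)(C)C
F4 | step 10 | tert-butyl (4S)-7-hydroxy-12-methoxy-4-methyl-11,14-dioxo-13-(propan-2-yl)-1,2,3,4-tetrahydrophenanthrene-4-carboxylate (plan locants) | COC1=C(C(C)C)C(=O)c2c(O)cc3c(c2C1=O)CCC[C@]3(C)C(=O)OC(C)(C)C
F5 | step 10 | 7-O-triisopropylsilyl ether of F4 | COC1=C(C(C)C)C(=O)c2c(O[Si](C(C)C)(C(C)C)C(C)C)cc3c(c2C1=O)CCC[C@]3(C)C(=O)OC(C)(C)C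
F6 | step 9 | 1-hydroxy derivative of 11 (racemic, both diastereomers) | COC1=C(C(C)C)C(=O)c2c(O[Si](C(C)C)(C(C)C)C(C)C)cc3c(c2C1=O)C(O)CCC3C
F7 | step 6 | 6-methylcyclohex-1-en-1-yl trifluoromethanesulfonate (racemic) | CC1CCCC=C1OS(=O)(=O)C(F)(F)F
F8 | step 6 | ethyl 2-(6-methylcyclohex-1-en-1-yl)acetate (racemic) | CCOC(=O)CC1=CCCCC1C
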